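**Plan**
- Cuts, in retrosynthetic order: nine O–benzyl bonds; the lower ring C, by removing the hydrogens from C-2, C-3 and C-4 to reach a 3-benzyloxyflavone and then cutting O1–C8a and C3–C4 into an o-fluorobenzoate (lower ring A carrying the whole upper unit) and an α-benzyloxy ketone (ring B, C-2, C-3, O-1); the interflavan C4–C6 bond (flavan-4-yl cation + bromofluorophenol); the upper ring C (flavonol from a chalcone).
- Forward: upper ring C (Algar–Flynn–Oyamada) and its hydrogenation; interflavan bond; Br → CO2Me; lower ring C by a one-pot Claisen/SNAr annulation; second hydrogenation; hydrogenolysis.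
- Enabling feature: on ring A of the lower unit, C-4 and C-8a are 1,3-related. An acyl carbon and an ortho carbon bearing fluorine (next to O-8) form a 1,3-dielectrophile that matches the O-1/C-3 enolate of a ketone whose C-3 is already oxygenated.
- Stereochemistry: C-2, C-3 and C-4 of each unit come from catalyst-controlled syn delivery of hydrogen to one face of a planar flavonol ether (all-cis). The upper C-4 comes from capture of the benzylic cation anti to the 3-benzyloxy and 2-aryl groups (3,4-trans).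

Key step: step 13

Remark 1: the (R,R)-ligand is written for both hydrogenations on the assumption that it delivers hydrogen to the face giving the (2R,3R) series; the (S,S)-ligand would be used if a trial on 7 showed the opposite sense. SINpEt·HBF4 = 1,3-bis[1-(naphthalen-1-yl)ethyl]imidazolinium tetrafluoroborate.
Remark 2: the descriptor at the upper C-4 is S in 15 and 25 but R in 16, 17, 21, 22, 23 and 24; the geometry (aryl trans to the 3-oxygen) is the same, only the CIP priority of the lower ring changes on O-benzylation.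

**Route**

Step 1
Reactants: 1 2,3,4-trihydroxyacetophenone
Product: 2 1-[3,4-bis(benzyloxy)-2-hydroxyphenyl]ethan-1-one
Conditions: BnBr (2.1 equiv), K2CO3, DMF, 50 °C
Reagents that add atoms: benzyl bromide, BrCc1ccccc1
Why: Williamson etherification; the 2-hydroxyl is hydrogen-bonded to the acetyl carbonyl, is the least reactive, and stays free for the later ring closure.

Step 2
Reactants: 2 1-[3,4-bis(benzyloxy)-2-hydroxyphenyl]ethan-1-one; 3 3,4-bis(benzyloxy)benzaldehyde
Product: 4 (E)-1-[3,4-bis(benzyloxy)-2-hydroxyphenyl]-3-[3,4-bis(benzyloxy)phenyl]prop-2-en-1-one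
Conditions: KOH, EtOH/THF, 23 °C
Reagents that add atoms: none
Why: Claisen–Schmidt condensation; E1cB dehydration of the aldol gives the E-enone.

Step 3
Reactants: 4 the 2'-hydroxychalcone
Product: 6 7,8-bis(benzyloxy)-2-[3,4-bis(benzyloxy)phenyl]-3-hydroxy-4H-chromen-4-one, via rac-trans-dihydroflavonol 5 (not isolated)
Conditions: H2O2 (30% aq), NaOH, MeOH/THF, 0 → 23 °C
Reagents that add atoms: hydrogen peroxide, OO
Why: Algar–Flynn–Oyamada reaction; with no 6'-substituent the oxidative cyclisation should follow the flavonol (not the aurone) pathway.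

Step 4
Reactants: 6 the flavonol
Product: 7 3,7,8-tris(benzyloxy)-2-[3,4-bis(benzyloxy)phenyl]-4H-chromen-4-one
Conditions: BnBr, K2CO3, DMF, 60 °C
Reagents that add atoms: benzyl bromide, BrCc1ccccc1
Why: Williamson etherification of the acidic 3-hydroxyl; it removes the only acidic proton before the base-activated hydrogenation.

Step 5
Reactants: 7 the pentabenzyl flavonol ether
Product: 9 (2R,3R,4R)-3,7,8-tris(benzyloxy)-2-[3,4-bis(benzyloxy)phenyl]chroman-4-ol, via cis-flavanone 8 (not isolated)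
Conditions: H2 (100 bar), Ru(cod)(2-methylallyl)2 (5 mol%), (R,R)-SINpEt·HBF4 (10 mol%), KOtBu (12 mol%), toluene, 40 °C
Reagents that add atoms: none
Why: Proposed new method: a chiral Ru–bis(NHC) hydride is expected to add H2 syn across the tetrasubstituted C2=C3 bond from one enantioface (giving the 2,3-cis ketone 8) and then to reduce C4=O from the same face, anti to the 2-aryl and 3-benzyloxy groups, so that all three hydrogens enter cis under catalyst control; the closest known reaction types are the Ru–NHC-catalysed asymmetric hydrogenation of flavones and chromones to cis-flavan-4-ols and the heterogeneous hydrogenation of flavonols to 2,3-cis-3,4-cis-flavan-3,4-diols, the new element being the 3-alkoxy-substituted C=C bond.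

Step 6
Reactants: 10 3-fluoro-2-hydroxybenzaldehyde
Product: 11 2-(benzyloxy)-3-fluorobenzaldehyde
Conditions: BnBr, K2CO3, DMF, 23 °C
Reagents that add atoms: benzyl bromide, BrCc1ccccc1
Why: Williamson etherification of the phenol.

Step 7
Reactants: 11 2-(benzyloxy)-3-fluorobenzaldehyde
Product: 13 2-(benzyloxy)-3-fluorophenol, via aryl formate 12 (not isolated)
Conditions: mCPBA, CH2Cl2, 23 °C; then K2CO3 (cat.), MeOH
Reagents that add atoms: 3-chloroperoxybenzoic acid, OOC(=O)c1cccc(Cl)c1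
Why: Baeyer–Villiger (Dakin-type) oxidation; the ortho-alkoxy aryl group migrates in preference to hydrogen, and methanolysis of the formate frees the phenol at a fixed position.

Step 8
Reactants: 13 2-(benzyloxy)-3-fluorophenol
Product: 14 2-(benzyloxy)-4-bromo-3-fluorophenol
Conditions: NBS, MeCN, 0 °C
Reagents that add atoms: N-bromosuccinimide, O=C1CCC(=O)N1Br
Why: Electrophilic bromination para to the free hydroxyl; it blocks that position and installs the handle for the later carbonylation.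

Step 9
Reactants: 9 the upper flavan-4-ol; 14 2-(benzyloxy)-4-bromo-3-fluorophenol
Product: 15 2-(benzyloxy)-4-bromo-3-fluoro-6-[(2R,3R,4S)-3,7,8-tris(benzyloxy)-2-[3,4-bis(benzyloxy)phenyl]chroman-4-yl]phenol
Conditions: 14 in fivefold excess, BF3·OEt2 (20 mol%), 4 Å molecular sieves, CH2Cl2, −40 → 0 °C
Reagents that add atoms: none
Why: Friedel–Crafts alkylation: BF3 ionises the 4-hydroxyl (the water formed is taken up by the sieves), and the benzylic C-4 cation, stabilised by the para 7-benzyloxy group, is attacked by 14 ortho to its free hydroxyl (para position blocked by Br, the twisted 2-benzyloxy group a weak director) from the face anti to the 3-benzyloxy and 2-aryl groups, which sets the upper C-4 as 3,4-trans.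

Step 10
Reactants: 15 the coupled phenol
Product: 16 (2R,3R,4R)-3,7,8-tris(benzyloxy)-2-[3,4-bis(benzyloxy)phenyl]-4-[2,3-bis(benzyloxy)-5-bromo-4-fluorophenyl]chromane
Conditions: BnBr, K2CO3, DMF, 50 °C
Reagents that add atoms: benzyl bromide, BrCc1ccccc1
Why: Williamson etherification of the remaining phenol, so that no acidic proton interferes with the enolate chemistry of step 13.

Step 11
Reactants: 16 the aryl bromide
Product: 17 methyl 3,4-bis(benzyloxy)-2-fluoro-5-[(2R,3R,4R)-3,7,8-tris(benzyloxy)-2-[3,4-bis(benzyloxy)phenyl]chroman-4-yl]benzoate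
Conditions: CO (1 atm), Pd(OAc)2 (5 mol%), Xantphos (6 mol%), Et3N, MeOH/toluene, 80 °C
Reagents that add atoms: carbon monoxide, [C-]#[O+]; methanol, CO
Why: Palladium-catalysed methoxycarbonylation: zerovalent palladium inserts into C–Br (C–F inert), CO inserts, and methanolysis of the acyl complex places the future C-4 ortho to fluorine.

Step 12
Reactants: 18 4-(benzyloxy)phenylmagnesium bromide (commercial THF solution); 19 2-(benzyloxy)-N-methoxy-N-methylacetamide
Product: 20 2-(benzyloxy)-1-[4-(benzyloxy)phenyl]ethan-1-one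
Conditions: THF, 0 °C; aq NH4Cl
Reagents that add atoms: none
Why: Weinreb ketone synthesis; the chelated tetrahedral adduct prevents over-addition.

Step 13
Reactants: 17 the o-fluorobenzoate; 20 the α-benzyloxy ketone
Product: 22 3,7,8-tris(benzyloxy)-2-[4-(benzyloxy)phenyl]-6-[(2R,3R,4R)-3,7,8-tris(benzyloxy)-2-[3,4-bis(benzyloxy)phenyl]chroman-4-yl]-4H-chromen-4-one, via 1,3-diketone 21 (not isolated)
Conditions: 20 (2.2 equiv), KN(SiMe3)2 (2.2 equiv), THF, −78 °C; add 17, −78 → 23 °C; then DMF, 80 °C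
Reagents that add atoms: none
Why: The potassium enolate of 20, a 1,3-O,C-dinucleophile whose carbon already bears the C-3 oxygen, is C-acylated by the ester of 17 (Claisen condensation, driven by formation of the diketonate of 21); the enolate oxygen then displaces fluoride at C-8a by addition–elimination, the Meisenheimer adduct being stabilised by the ortho C-4 carbonyl. The closest known reaction type is the tandem C-acylation/intramolecular SNAr annulation of 2-fluorobenzoyl electrophiles with ketone enolates to chromones and flavones. Ring C of the lower unit closes as a six-membered ring by O-attack on the aromatic C-8a (6-exo-trig with respect to the C8a=C8 bond). No stereocentre is formed: the step delivers the planar 3-benzyloxyflavone on which step 14 sets C-2, C-3 and C-4 together, and the upper-unit stereocentres should be untouched because the only bases present are enolates. The selectivities needed are C- over O-acylation (thermodynamic diketonate), O- over C-arylation (C-attack would need a four-membered ring) and attack at C-8a only (the single leaving group, ortho to the acyl group).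

Step 14
Reactants: 22 the dimeric 3-benzyloxyflavone
Product: 24 (2R,3R,4R)-3,7,8-tris(benzyloxy)-2-[4-(benzyloxy)phenyl]-6-[(2R,3R,4R)-3,7,8-tris(benzyloxy)-2-[3,4-bis(benzyloxy)phenyl]chroman-4-yl]chroman-4-ol, via cis-flavanone 23 (not isolated)
Conditions: H2 (100 bar), Ru(cod)(2-methylallyl)2 (5 mol%), (R,R)-SINpEt·HBF4 (10 mol%), KOtBu (12 mol%), toluene, 40 °C
Reagents that add atoms: none
Why: Proposed new method: as in step 5, syn addition of H2 to one enantioface of the C2=C3 bond followed by ketone reduction anti to the new 2-aryl and 3-benzyloxy groups should give the all-cis (2R,3R,4R) triad under catalyst control, the distant upper unit exerting no bias; the closest known reaction types are the Ru–NHC-catalysed asymmetric hydrogenation of flavones to cis-flavan-4-ols and the heterogeneous all-cis hydrogenation of flavonols.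

Step 15
Reactants: 24 the nonabenzyl ether
Product: 25 (2R,3R,4R)-2-(4-hydroxyphenyl)-6-[(2R,3R,4S)-2-(3,4-dihydroxyphenyl)-3,7,8-trihydroxychroman-4-yl]chromane-3,4,7,8-tetrol
Conditions: H2 (1 atm), Pd(OH)2/C, THF/MeOH, 23 °C
Reagents that add atoms: none
Why: Hydrogenolysis of the nine benzyl ethers under neutral conditions; these should cleave much faster than the benzylic C4–OH and the ring C2–O1 bonds, and no acid is present to ionise C-4.

**Compound list**
1 | 2,3,4-trihydroxyacetophenone | CC(=O)c1ccc(O)c(O)c1O | starting material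
2 | 1-[3,4-bis(benzyloxy)-2-hydroxyphenyl]ethan-1-one | CC(=O)c1ccc(OCc2ccccc2)c(OCc2ccccc2)c1O | intermediate
3 | 3,4-bis(benzyloxy)benzaldehyde | O=Cc1ccc(OCc2ccccc2)c(OCc2ccccc2)c1 | starting material
4 | (E)-1-[3,4-bis(benzyloxy)-2-hydroxyphenyl]-3-[3,4-bis(benzyloxy)phenyl]prop-2-en-1-one | O=C(/C=C/c1ccc(OCc2ccccc2)c(OCc2ccccc2)c1)c1ccc(OCc2ccccc2)c(OCc2ccccc2)c1O | intermediate
5 | rac-trans-7,8-bis(benzyloxy)-2-[3,4-bis(benzyloxy)phenyl]-3-hydroxychroman-4-one (racemate, (2R,3R) enantiomer drawn; not isolated) | c1ccccc1COc1ccc(cc1OCc1ccccc1)[C@H]1Oc2c(ccc(OCc3ccccc3)c2OCc2ccccc2)C(=O)[C@@H]1O | intermediate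
6 | 7,8-bis(benzyloxy)-2-[3,4-bis(benzyloxy)phenyl]-3-hydroxy-4H-chromen-4-one | O=c1c(O)c(-c2ccc(OCc3ccccc3)c(OCc3ccccc3)c2)oc2c(OCc3ccccc3)c(OCc3ccccc3)ccc12 | intermediate
7 | 3,7,8-tris(benzyloxy)-2-[3,4-bis(benzyloxy)phenyl]-4H-chromen-4-one | O=c1c(OCc2ccccc2)c(-c2ccc(OCc3ccccc3)c(OCc3ccccc3)c2)oc2c(OCc3ccccc3)c(OCc3ccccc3)ccc12 | intermediate
8 | (2R,3S)-3,7,8-tris(benzyloxy)-2-[3,4-bis(benzyloxy)phenyl]chroman-4-one (2,3-cis; not isolated) | c1ccccc1COc1ccc(cc1OCc1ccccc1)[C@H]1Oc2c(ccc(OCc3ccccc3)c2OCc2ccccc2)C(=O)[C@H]1OCc1ccccc1 | intermediate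
9 | (2R,3R,4R)-3,7,8-tris(benzyloxy)-2-[3,4-bis(benzyloxy)phenyl]chroman-4-ol (all-cis) | c1ccccc1COc1ccc(cc1OCc1ccccc1)[C@H]1Oc2c(ccc(OCc3ccccc3)c2OCc2ccccc2)[C@@H](O)[C@H]1OCc1ccccc1 | intermediate
10 | 3-fluoro-2-hydroxybenzaldehyde | O=Cc1cccc(F)c1O | starting material
11 | 2-(benzyloxy)-3-fluorobenzaldehyde | O=Cc1cccc(F)c1OCc1ccccc1 | intermediate
12 | 2-(benzyloxy)-3-fluorophenyl formate (not isolated) | O=COc1cccc(F)c1OCc1ccccc1 | intermediate
13 | 2-(benzyloxy)-3-fluorophenol | Oc1cccc(F)c1OCc1ccccc1 | intermediate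
14 | 2-(benzyloxy)-4-bromo-3-fluorophenol | Oc1ccc(Br)c(F)c1OCc1ccccc1 | intermediate
15 | 2-(benzyloxy)-4-bromo-3-fluoro-6-[(2R,3R,4S)-3,7,8-tris(benzyloxy)-2-[3,4-bis(benzyloxy)phenyl]chroman-4-yl]phenol | Oc1c(OCc2ccccc2)c(F)c(Br)cc1[C@H]2c3ccc(OCc4ccccc4)c(OCc4ccccc4)c3O[C@H](c3ccc(OCc4ccccc4)c(OCc4ccccc4)c3)[C@@H]2OCc2ccccc2 | intermediate
16 | (2R,3R,4R)-3,7,8-tris(benzyloxy)-2-[3,4-bis(benzyloxy)phenyl]-4-[2,3-bis(benzyloxy)-5-bromo-4-fluorophenyl]chromane | c1ccccc1COc1c(OCc2ccccc2)c(F)c(Br)cc1[C@H]2c3ccc(OCc4ccccc4)c(OCc4ccccc4)c3O[C@H](c3ccc(OCc4ccccc4)c(OCc4ccccc4)c3)[C@@H]2OCc2ccccc2 | intermediate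
17 | methyl 3,4-bis(benzyloxy)-2-fluoro-5-[(2R,3R,4R)-3,7,8-tris(benzyloxy)-2-[3,4-bis(benzyloxy)phenyl]chroman-4-yl]benzoate | COC(=O)c1cc([C@H]2c3ccc(OCc4ccccc4)c(OCc4ccccc4)c3O[C@H](c3ccc(OCc4ccccc4)c(OCc4ccccc4)c3)[C@@H]2OCc2ccccc2)c(OCc2ccccc2)c(OCc2ccccc2)c1F | intermediate
18 | 4-(benzyloxy)phenylmagnesium bromide | Br[Mg]c1ccc(OCc2ccccc2)cc1 | starting material
19 | 2-(benzyloxy)-N-methoxy-N-methylacetamide | CON(C)C(=O)COCc1ccccc1 | starting material
20 | 2-(benzyloxy)-1-[4-(benzyloxy)phenyl]ethan-1-one | O=C(COCc1ccccc1)c1ccc(OCc2ccccc2)cc1 | intermediate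
21 | 2-(benzyloxy)-1-[4-(benzyloxy)phenyl]-3-[3,4-bis(benzyloxy)-2-fluoro-5-(upper flavan-4-yl)phenyl]propane-1,3-dione (present as its potassium enolate, C-2 of the dione unassigned; not isolated) | O=C(c1ccc(OCc2ccccc2)cc1)C(OCc1ccccc1)C(=O)c1cc([C@H]2c3ccc(OCc4ccccc4)c(OCc4ccccc4)c3O[C@H](c3ccc(OCc4ccccc4)c(OCc4ccccc4)c3)[C@@H]2OCc2ccccc2)c(OCc2ccccc2)c(OCc2ccccc2)c1F | intermediate
22 | 3,7,8-tris(benzyloxy)-2-[4-(benzyloxy)phenyl]-6-[(2R,3R,4R)-3,7,8-tris(benzyloxy)-2-[3,4-bis(benzyloxy)phenyl]chroman-4-yl]-4H-chromen-4-one | O=c1c(OCc2ccccc2)c(-c2ccc(OCc3ccccc3)cc2)oc2c(OCc3ccccc3)c(OCc3ccccc3)c([C@H]3c4ccc(OCc5ccccc5)c(OCc5ccccc5)c4O[C@H](c4ccc(OCc5ccccc5)c(OCc5ccccc5)c4)[C@@H]3OCc3ccccc3)cc12 | intermediate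
23 | (2R,3S)-3,7,8-tris(benzyloxy)-2-[4-(benzyloxy)phenyl]-6-[(2R,3R,4R)-upper flavan-4-yl]chroman-4-one (2,3-cis; not isolated) | c1ccccc1COc1ccc(cc1)[C@H]1Oc2c(cc([C@H]3c4ccc(OCc5ccccc5)c(OCc5ccccc5)c4O[C@H](c4ccc(OCc5ccccc5)c(OCc5ccccc5)c4)[C@@H]3OCc3ccccc3)c(OCc3ccccc3)c2OCc2ccccc2)C(=O)[C@H]1OCc1ccccc1 | intermediate
24 | (2R,3R,4R)-3,7,8-tris(benzyloxy)-2-[4-(benzyloxy)phenyl]-6-[(2R,3R,4R)-3,7,8-tris(benzyloxy)-2-[3,4-bis(benzyloxy)phenyl]chroman-4-yl]chroman-4-ol | c1ccccc1COc1ccc(cc1)[C@H]1Oc2c(cc([C@H]3c4ccc(OCc5ccccc5)c(OCc5ccccc5)c4O[C@H](c4ccc(OCc5ccccc5)c(OCc5ccccc5)c4)[C@@H]3OCc3ccccc3)c(OCc3ccccc3)c2OCc2ccccc2)[C@@H](O)[C@H]1OCc1ccccc1 | intermediate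
25 | (2R,3R,4R)-2-(4-hydroxyphenyl)-6-[(2R,3R,4S)-2-(3,4-dihydroxyphenyl)-3,7,8-trihydroxychroman-4-yl]chromane-3,4,7,8-tetrol | Oc1ccc([C@H]2Oc3c(cc([C@H]4c5ccc(O)c(O)c5O[C@H](c5ccc(O)c(O)c5)[C@@H]4O)c(O)c3O)[C@@H](O)[C@H]2O)cc1 | target

**Totals**
Total steps: 15. Longest linear sequence: 11 steps (steps 1–5, 9–11, 13–15).

**Steps most likely to fail**

1. Step 14 (labelled). Hydrogen uptake at the hindered tetrasubstituted C2=C3 bond of the large substrate may be too slow. The catalyst may discriminate the two faces poorly. The basic medium may epimerise C-3 of 23 before the ketone is reduced, giving a 2,3-trans product. Fallback with known chemistry, from 22 back to 24: heterogeneous hydrogenation (H2, PtO2, EtOAc/EtOH), the classical all-cis reduction of flavonol ethers, would give 24 together with its lower-unit (2S,3S,4S) diastereomer F1. Because the upper unit is fixed these are diastereomers, and 24 would be separated by chromatography.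

2. Step 5 (labelled). The same three processes apply: no turnover on the 3-alkoxy-substituted double bond, poor enantioface selection, or C-3 epimerisation of 8. Fallback with known chemistry, from 7 back to 9: hydrogenation over PtO2 would give the racemic all-cis alcohol, that is 9 and its enantiomer (2S,3S,4S)-3,7,8-tris(benzyloxy)-2-[3,4-bis(benzyloxy)phenyl]chroman-4-ol F2. Esterification of the mixture with (S)-2-methoxy-2-phenylacetic acid (DCC, DMAP, CH2Cl2) would give the diastereomeric esters, the (S)-O-methylmandelate of 9 F3 and the (S)-O-methylmandelate of the enantiomer F4. These would be separated by chromatography or crystallisation, and methanolysis of F3 (K2CO3, MeOH/THF) would return 9.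

3. Step 9. The weakly nucleophilic bromofluorophenol may lose the competition for the C-4 cation. Competing processes are O-alkylation to an aryl ether, self-condensation of the cation with benzyloxy-substituted rings of a second flavan, and proton loss to the flav-3-ene. Fallback, from 9 back to 15: capture of the cation by benzyl mercaptan (BnSH, BF3·OEt2 cat., CH2Cl2, −20 °C) should give (2R,3S,4S)-4-(benzylsulfanyl)-3,7,8-tris(benzyloxy)-2-[3,4-bis(benzyloxy)phenyl]chromane F5. Thiophilic activation of F5 with AgBF4 in THF at 0 °C, in the presence of excess 14 and without any Brønsted or hard Lewis acid, should then give 15; this mode of activation is the one established for flavans with poorly nucleophilic pyrogallol-type partners.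

**Further compounds**
F1 | step 14 | (2S,3S,4S)-3,7,8-tris(benzyloxy)-2-[4-(benzyloxy)phenyl]-6-[(2R,3R,4R)-3,7,8-tris(benzyloxy)-2-[3,4-bis(benzyloxy)phenyl]chroman-4-yl]chroman-4-ol | c1ccccc1COc1ccc(cc1)[C@@H]1Oc2c(cc([C@H]3c4ccc(OCc5ccccc5)c(OCc5ccccc5)c4O[C@H](c4ccc(OCc5ccccc5)c(OCc5ccccc5)c4)[C@@H]3OCc3ccccc3)c(OCc3ccccc3)c2OCc2ccccc2)[C@H](O)[C@@H]1OCc1ccccc1
F2 | step 5 | (2S,3S,4S)-3,7,8-tris(benzyloxy)-2-[3,4-bis(benzyloxy)phenyl]chroman-4-ol | c1ccccc1COc1ccc(cc1OCc1ccccc1)[C@@H]1Oc2c(ccc(OCc3ccccc3)c2OCc2ccccc2)[C@H](O)[C@@H]1OCc1ccccc1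
F3 | step 5 | (S)-2-methoxy-2-phenylacetate (ester at O-4) of 9 | c1ccccc1COc1ccc(cc1OCc1ccccc1)[C@H]1Oc2c(ccc(OCc3ccccc3)c2OCc2ccccc2)[C@@H](OC(=O)[C@@H](OC)c2ccccc2)[C@H]1OCc1ccccc1
F4 | step 5 | (S)-2-methoxy-2-phenylacetate (ester at O-4) of F2 | c1ccccc1COc1ccc(cc1OCc1ccccc1)[C@@H]1Oc2c(ccc(OCc3ccccc3)c2OCc2ccccc2)[C@H](OC(=O)[C@@H](OC)c2ccccc2)[C@@H]1OCc1ccccc1
F5 | step 9 | (2R,3S,4S)-4-(benzylsulfanyl)-3,7,8-tris(benzyloxy)-2-[3,4-bis(benzyloxy)phenyl]chromane | c1ccccc1CS[C@H]2c3ccc(OCc4ccccc4)c(OCc4ccccc4)c3O[C@H](c3ccc(OCc4ccccc4)c(OCc4ccccc4)c3)[C@@H]2OCc2ccccc2
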